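Locants follow bicyclo[8.2.0]dodecane numbering of the target: C1 = methyl-bearing ring-fusion carbon, C10 = the other fusion carbon, C11 and C12 (isopropenyl) complete the cyclobutane, C4 carries the acrylate, C6 the prenyl group, C7 the methylidene.
Ten-membered ring (closed last): the C7–C8 bond, by one-pot hydroboration / B-alkyl Suzuki–Miyaura macrocyclisation of a vinyl group on cyclobutane carbon C10 with a 2-iodoalkene at C7. The enabling feature is the exocyclic C7=CH2, whose sp2 carbon is tied through the C8–C9 ethano unit to C10, together with the trans placement of the two ring arms on the adjacent cyclobutane carbons C1 and C10.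
Chain C2–C7: the C3–C4 bond by ligand-controlled copper-catalysed conjugate addition of a cyclobutylethyl Grignard reagent to an enoate (sets C4); C6 set by rhodium-catalysed conjugate alkynylation of a dienal; acrylate unveiled after ring closure by α-methylenation.
Cyclobutane (first ring of the skeleton): asymmetric conjugate addition/enolate alkylation on 2-methylcyclopent-2-en-1-one (sets C12 and C1), then Wolff ring contraction of this temporary five-membered ring (C10 by equilibration); ring order: cyclobutane, then the ten-membered ring.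

Key step: step 16

Remark: for the ligand-controlled steps 1, 11 and 13 the ligand antipode called for is the one expected to give the drawn configuration; the mirror-image ligand would be used should the facial sense prove opposite.

Step 1
Reactants: 1 2-methylcyclopent-2-en-1-one
Product: 3 tert-butyl 2-[(1R,5R)-1-methyl-2-oxo-5-(prop-1-en-2-yl)cyclopentyl]acetate, via magnesium enolate 2 (not isolated)
Conditions: CH2=C(CH3)MgBr, Cu(OTf)2 (3 mol%), chiral N-heterocyclic carbene ligand from a C2-symmetric imidazolinium salt (4 mol%), Et2O, −30 °C; then BrCH2CO2tBu, DMPU, −30 °C to rt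
Reagents that add atoms: isopropenylmagnesium bromide, C=C(C)[Mg]Br; tert-butyl bromoacetate, CC(C)(C)OC(=O)CBr
Why: Copper-catalysed asymmetric conjugate addition of the alkenyl Grignard reagent should set the isopropenyl-bearing carbon under ligand control, and the magnesium enolate is then C-alkylated on the face anti to that group, which fixes the quaternary carbon with the acetate arm trans and the methyl cis to isopropenyl (three-component conjugate addition–enolate alkylation).

Step 2
Reactants: 3 tert-butyl 2-[(1R,5R)-1-methyl-2-oxo-5-(prop-1-en-2-yl)cyclopentyl]acetate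
Product: 6 tert-butyl 2-[(1R,5R)-3-diazo-1-methyl-2-oxo-5-(prop-1-en-2-yl)cyclopentyl]acetate, via lithium enolate 4 (not isolated), via trifluoroacetyl ketone 5 (not isolated)
Conditions: LiN(SiMe3)2, THF, −78 °C; CF3CO2CH2CF3; aq. HCl work-up; then MsN3, Et3N, H2O, MeCN, rt
Reagents that add atoms: methanesulfonyl azide, CS(=O)(=O)N=[N+]=[N-]
Why: Detrifluoroacetylative (Regitz-type) diazo transfer, regiospecific because the ketone has only one enolisable α-carbon (the other is quaternary), and neither stereocentre is touched.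

Step 3
Reactants: 6 tert-butyl 2-[(1R,5R)-3-diazo-1-methyl-2-oxo-5-(prop-1-en-2-yl)cyclopentyl]acetate
Product: 8 methyl (1R,2R,3R)-2-(2-tert-butoxy-2-oxoethyl)-2-methyl-3-(prop-1-en-2-yl)cyclobutane-1-carboxylate, via ketene 7 (not isolated)
Conditions: hν (350 nm), MeOH, rt; then NaOMe (cat.), MeOH, 40 °C
Reagents that add atoms: methanol, CO
Why: Photochemical Wolff rearrangement, in which loss of N2 and 1,2-shift of the quaternary carbon with retention contract the ring to a cyclobutylketene that methanol traps; methoxide equilibration of the new α-stereocentre should favour the ester cis to methyl and isopropenyl, the arrangement in which ester, isopropenyl and the acetate arm are all pseudo-equatorial on the puckered four-membered ring (thermodynamic control, minor epimer recyclable).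

Step 4
Reactants: 8 methyl (1R,2R,3R)-2-(2-tert-butoxy-2-oxoethyl)-2-methyl-3-(prop-1-en-2-yl)cyclobutane-1-carboxylate
Product: 9 tert-butyl 2-[(1R,2R,4R)-2-formyl-1-methyl-4-(prop-1-en-2-yl)cyclobutyl]acetate
Conditions: iBu2AlH (1.1 equiv), CH2Cl2, −78 °C; aq. sodium potassium tartrate
Reagents that add atoms: none
Why: Low-temperature iBu2AlH reduction should stop at the aluminium hemiacetal of the methyl ester and spare the bulkier neopentyl-type tert-butyl ester, so the aldehyde is released only on work-up with its α-stereocentre in the preferred configuration.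

Step 5
Reactants: 9 tert-butyl 2-[(1R,2R,4R)-2-formyl-1-methyl-4-(prop-1-en-2-yl)cyclobutyl]acetate
Product: 10 tert-butyl 2-[(1S,2S,4R)-2-ethenyl-1-methyl-4-(prop-1-en-2-yl)cyclobutyl]acetate
Conditions: Ph3PCH3Br, KOtBu, THF, 0 °C
Reagents that add atoms: methyltriphenylphosphonium bromide, C[P+](c1ccccc1)(c1ccccc1)c1ccccc1.[Br-]
Why: Wittig methylenation of the hindered aldehyde with the unstabilised ylide is fast at 0 °C and should not disturb the α-stereocentre, which in any case sits in its thermodynamically preferred configuration (the descriptor changes only through the priority rules).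

Step 6
Reactants: 10 tert-butyl 2-[(1S,2S,4R)-2-ethenyl-1-methyl-4-(prop-1-en-2-yl)cyclobutyl]acetate
Product: 11 2-[(1S,2S,4R)-2-ethenyl-1-methyl-4-(prop-1-en-2-yl)cyclobutyl]ethan-1-ol
Conditions: LiAlH4, THF, 0 °C to rt
Reagents that add atoms: none
Why: Hydride reduction of the tert-butyl ester to the primary alcohol, the isolated alkenes being inert to LiAlH4.

Step 7
Reactants: 11 2-[(1S,2S,4R)-2-ethenyl-1-methyl-4-(prop-1-en-2-yl)cyclobutyl]ethan-1-ol
Product: 12 (1S,2S,4R)-1-(2-bromoethyl)-2-ethenyl-1-methyl-4-(prop-1-en-2-yl)cyclobutane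
Conditions: CBr4, PPh3, CH2Cl2, 0 °C
Reagents that add atoms: carbon tetrabromide, BrC(Br)(Br)Br
Why: Appel reaction, an SN2 displacement of the oxyphosphonium group at the unhindered primary carbon under neutral conditions that leave the alkenes alone.

Step 8
Reactants: 13 prop-2-yn-1-ol; 14 1-bromo-3-methylbut-2-ene
Product: 15 6-methylhept-5-en-2-yn-1-ol
Conditions: CuI (10 mol%), K2CO3, Bu4NCl (cat.), DMF, rt
Reagents that add atoms: none
Why: Copper-catalysed coupling of the terminal alkyne (as its copper acetylide) with the primary allylic bromide at its unsubstituted carbon should build the skipped enyne with the free hydroxyl tolerated.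

Step 9
Reactants: 15 6-methylhept-5-en-2-yn-1-ol
Product: 16 (2E)-6-methylhepta-2,5-dien-1-ol
Conditions: LiAlH4, THF, reflux
Reagents that add atoms: none
Why: Hydroxyl-directed trans-hydroalumination of the propargylic alcohol followed by protonolysis gives the (E)-allylic alcohol and does not touch the isolated trisubstituted alkene.

Step 10
Reactants: 16 (2E)-6-methylhepta-2,5-dien-1-ol
Product: 17 (2E)-6-methylhepta-2,5-dienal
Conditions: MnO2, CH2Cl2, rt
Reagents that add atoms: none
Why: MnO2 oxidises the allylic alcohol to the enal under neutral conditions, which avoids base-mediated migration of the skipped alkene into conjugation.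

Step 11
Reactants: 17 (2E)-6-methylhepta-2,5-dienal
Product: 18 (3R)-6-methyl-3-{[tri(propan-2-yl)silyl]ethynyl}hept-5-enal
Conditions: HC≡CSi(iPr)3, [Rh(OAc)(C2H4)2]2 (2.5 mol%), (S)-DTBM-SEGPHOS (6 mol%), MeOH, 40 °C
Reagents that add atoms: ethynyltri(propan-2-yl)silane, C#C[Si](C(C)C)(C(C)C)C(C)C
Why: Rhodium-catalysed asymmetric conjugate alkynylation of the β-alkyl enal, in which the alkynylrhodium species adds to the enal face selected by the bisphosphine to set the future C6 (3R here), the bulky silyl group suppressing alkyne dimerisation.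

Step 12
Reactants: 18 (3R)-6-methyl-3-{[tri(propan-2-yl)silyl]ethynyl}hept-5-enal
Product: 19 methyl (2E,5S)-8-methyl-5-{[tri(propan-2-yl)silyl]ethynyl}nona-2,7-dienoate
Conditions: Ph3P=CHCO2Me, CH2Cl2, rt
Reagents that add atoms: methyl (triphenyl-λ5-phosphanylidene)acetate, COC(=O)C=P(c1ccccc1)(c1ccccc1)c1ccccc1
Why: Wittig olefination with the stabilised ylide gives the (E)-enoate under neutral conditions, so the β-stereocentre of the aldehyde is not at risk (its descriptor changes only through the priority rules).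

Step 13
Reactants: 12 (1S,2S,4R)-1-(2-bromoethyl)-2-ethenyl-1-methyl-4-(prop-1-en-2-yl)cyclobutane; 19 methyl (2E,5S)-8-methyl-5-{[tri(propan-2-yl)silyl]ethynyl}nona-2,7-dienoate
Product: 21 methyl (3S,5S)-3-{2-[(1S,2S,4R)-2-ethenyl-1-methyl-4-(prop-1-en-2-yl)cyclobutyl]ethyl}-8-methyl-5-{[tri(propan-2-yl)silyl]ethynyl}non-7-enoate, via Grignard reagent 20 (not isolated)
Conditions: Mg, Et2O, rt (12 to 20); then 19, CuBr·SMe2 (5 mol%), (S,Rp)-Josiphos (6 mol%), t-BuOMe, −75 °C; aq. HCl
Reagents that add atoms: none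
Why: Copper/ferrocenyl-diphosphine-catalysed enantioselective conjugate addition of the Grignard reagent to the (E)-enoate forms the C3–C4 bond of the target and sets C4 by ligand-controlled delivery of the alkyl group to the β-carbon face that gives 3S, the low temperature suppressing 1,2-addition.

Step 14
Reactants: 21 methyl (3S,5S)-3-{2-[(1S,2S,4R)-2-ethenyl-1-methyl-4-(prop-1-en-2-yl)cyclobutyl]ethyl}-8-methyl-5-{[tri(propan-2-yl)silyl]ethynyl}non-7-enoate
Product: 22 methyl (3S,5S)-3-{2-[(1S,2S,4R)-2-ethenyl-1-methyl-4-(prop-1-en-2-yl)cyclobutyl]ethyl}-5-ethynyl-8-methylnon-7-enoate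
Conditions: Bu4NF, THF, 0 °C to rt
Reagents that add atoms: none
Why: Fluoride cleaves the C(sp)–Si bond of the silylalkyne selectively to give the terminal alkyne.

Step 15
Reactants: 22 methyl (3S,5S)-3-{2-[(1S,2S,4R)-2-ethenyl-1-methyl-4-(prop-1-en-2-yl)cyclobutyl]ethyl}-5-ethynyl-8-methylnon-7-enoate
Product: 24 methyl (3S,5S)-3-{2-[(1S,2S,4R)-2-ethenyl-1-methyl-4-(prop-1-en-2-yl)cyclobutyl]ethyl}-5-(1-iodoethenyl)-8-methylnon-7-enoate, via iodoalkenylborane 23 (not isolated)
Conditions: B-iodo-9-BBN, pentane/CH2Cl2, −20 °C; then AcOH, 0 °C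
Reagents that add atoms: B-iodo-9-borabicyclo[3.3.1]nonane, IB1C2CCCC1CCC2
Why: syn-Iodoboration of the terminal alkyne places boron on the terminal and iodine on the internal carbon, and protodeboronation with acetic acid then gives the 2-iodo-1-alkene, while the alkenes do not undergo haloboration.

Step 16
Reactants: 24 methyl (3S,5S)-3-{2-[(1S,2S,4R)-2-ethenyl-1-methyl-4-(prop-1-en-2-yl)cyclobutyl]ethyl}-5-(1-iodoethenyl)-8-methylnon-7-enoate
Product: 26 methyl 2-[(1S,4S,6S,10R,12R)-1-methyl-7-methylidene-6-(3-methylbut-2-en-1-yl)-12-(prop-1-en-2-yl)bicyclo[8.2.0]dodecan-4-yl]acetate, via alkylborane 25 (not isolated)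
Conditions: 9-BBN dimer, THF, 0 °C to rt; then slow addition to Pd(dppf)Cl2 (15 mol%), AsPh3 (30 mol%), Cs2CO3, degassed DMF/THF/H2O, 50 °C, about 1 mM
Reagents that add atoms: none
Why: 9-BBN adds anti-Markovnikov to the only monosubstituted alkene (the vinyl group on C10) to give alkylborane 25, the 2-iodoalkene adds oxidatively to zerovalent palladium, the base-activated alkylborate transmetalates, and reductive elimination forms the C(sp2)–C(sp3) bond C7–C8. The closest known reaction type is the B-alkyl Suzuki–Miyaura macrocyclisation of a tethered alkyl-9-BBN and alkenyl halide. Mode of closure: the ten-membered ring closes by intramolecular cross-coupling at an sp2 carbon whose double bond stays outside the ring, so the C7 methylidene is delivered in the same event and the cyclobutane is a spectator. No new stereocentre is formed, and none of the five existing ones is epimerisable under these mildly basic conditions. The step needs site selectivity in the hydroboration, secured by the steric preference of 9-BBN for the monosubstituted vinyl group over the 1,1-disubstituted isopropenyl and iodoalkene and the trisubstituted prenyl double bonds, and ring closure in preference to oligomerisation, secured by high dilution and by the trans placement of the two arms on C1 and C10, which already imposes the turn of the trans-fused ring. The acrylate is still a saturated ester at this stage, so no intramolecular Heck pathway onto an electron-poor alkene can compete with transmetalation.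

Step 17
Reactants: 26 methyl 2-[(1S,4S,6S,10R,12R)-1-methyl-7-methylidene-6-(3-methylbut-2-en-1-yl)-12-(prop-1-en-2-yl)bicyclo[8.2.0]dodecan-4-yl]acetate
Product: 30 methyl 2-[(1S,4S,6R,10R,12R)-1-methyl-7-methylidene-6-(3-methylbut-2-en-1-yl)-12-(prop-1-en-2-yl)bicyclo[8.2.0]dodecan-4-yl]prop-2-enoate, via lithium enolate 27 (not isolated), via Mannich base 28 (not isolated), via ammonium iodide 29 (not isolated)
Conditions: LiN(iPr)2, THF, −78 °C; [Me2N=CH2]I, −78 °C to rt; then MeI, MeOH, rt; then DBU, CH2Cl2, rt (telescoped)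
Reagents that add atoms: N,N-dimethylmethaniminium iodide, C=[N+](C)C.[I-]
Why: α-Methylenation by Mannich reaction of the ester enolate with the iminium salt, N-methylation and E1cB (Hofmann-type) elimination of trimethylamine; C4 is β to the ester and cannot epimerise, the transient α-stereocentre is destroyed in the elimination, and the C6 descriptor changes to R only through the priority rules.

Compound list
1 | 2-methylcyclopent-2-en-1-one | CC1=CCCC1=O | starting material
2 | bromomagnesium (3R)-2-methyl-3-(prop-1-en-2-yl)cyclopent-1-en-1-olate | Br[Mg]OC1=C(C)[C@@H](C(C)=C)CC1 | intermediate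
3 | tert-butyl 2-[(1R,5R)-1-methyl-2-oxo-5-(prop-1-en-2-yl)cyclopentyl]acetate | O=C1CC[C@H](C(=C)C)[C@@]1(C)CC(=O)OC(C)(C)C | intermediate
4 | lithium (4R,5R)-5-(2-tert-butoxy-2-oxoethyl)-5-methyl-4-(prop-1-en-2-yl)cyclopent-1-en-1-olate | [Li]OC1=CC[C@H](C(=C)C)[C@@]1(C)CC(=O)OC(C)(C)C | intermediate
5 | tert-butyl 2-[(1R,5R)-1-methyl-2-oxo-5-(prop-1-en-2-yl)-3-(trifluoroacetyl)cyclopentyl]acetate (C3 unassigned, largely enolised) | O=C1C(C(=O)C(F)(F)F)C[C@H](C(=C)C)[C@@]1(C)CC(=O)OC(C)(C)C | intermediate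
6 | tert-butyl 2-[(1R,5R)-3-diazo-1-methyl-2-oxo-5-(prop-1-en-2-yl)cyclopentyl]acetate | O=C1C(=[N+]=[N-])C[C@H](C(=C)C)[C@@]1(C)CC(=O)OC(C)(C)C | intermediate
7 | tert-butyl 2-[(1R,4R)-1-methyl-2-(oxomethylidene)-4-(prop-1-en-2-yl)cyclobutyl]acetate | O=C=C1C[C@H](C(=C)C)[C@@]1(C)CC(=O)OC(C)(C)C | intermediate
8 | methyl (1R,2R,3R)-2-(2-tert-butoxy-2-oxoethyl)-2-methyl-3-(prop-1-en-2-yl)cyclobutane-1-carboxylate | COC(=O)[C@@H]1C[C@H](C(=C)C)[C@@]1(C)CC(=O)OC(C)(C)C | intermediate
9 | tert-butyl 2-[(1R,2R,4R)-2-formyl-1-methyl-4-(prop-1-en-2-yl)cyclobutyl]acetate | O=C[C@@H]1C[C@H](C(=C)C)[C@@]1(C)CC(=O)OC(C)(C)C | intermediate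
10 | tert-butyl 2-[(1S,2S,4R)-2-ethenyl-1-methyl-4-(prop-1-en-2-yl)cyclobutyl]acetate | C=C[C@@H]1C[C@H](C(=C)C)[C@@]1(C)CC(=O)OC(C)(C)C | intermediate
11 | 2-[(1S,2S,4R)-2-ethenyl-1-methyl-4-(prop-1-en-2-yl)cyclobutyl]ethan-1-ol | C=C[C@@H]1C[C@H](C(=C)C)[C@@]1(C)CCO | intermediate
12 | (1S,2S,4R)-1-(2-bromoethyl)-2-ethenyl-1-methyl-4-(prop-1-en-2-yl)cyclobutane | C=C[C@@H]1C[C@H](C(=C)C)[C@@]1(C)CCBr | intermediate
13 | prop-2-yn-1-ol | C#CCO | starting material
14 | 1-bromo-3-methylbut-2-ene | CC(C)=CCBr | starting material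
15 | 6-methylhept-5-en-2-yn-1-ol | CC(C)=CCC#CCO | intermediate
16 | (2E)-6-methylhepta-2,5-dien-1-ol | CC(C)=CC/C=C/CO | intermediate
17 | (2E)-6-methylhepta-2,5-dienal | CC(C)=CC/C=C/C=O | intermediate
18 | (3R)-6-methyl-3-{[tri(propan-2-yl)silyl]ethynyl}hept-5-enal | O=CC[C@H](C#C[Si](C(C)C)(C(C)C)C(C)C)CC=C(C)C | intermediate
19 | methyl (2E,5S)-8-methyl-5-{[tri(propan-2-yl)silyl]ethynyl}nona-2,7-dienoate | COC(=O)/C=C/C[C@H](C#C[Si](C(C)C)(C(C)C)C(C)C)CC=C(C)C | intermediate
20 | bromo{2-[(1S,2S,4R)-2-ethenyl-1-methyl-4-(prop-1-en-2-yl)cyclobutyl]ethyl}magnesium | C=C[C@@H]1C[C@H](C(=C)C)[C@@]1(C)CC[Mg]Br | intermediate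
21 | methyl (3S,5S)-3-{2-[(1S,2S,4R)-2-ethenyl-1-methyl-4-(prop-1-en-2-yl)cyclobutyl]ethyl}-8-methyl-5-{[tri(propan-2-yl)silyl]ethynyl}non-7-enoate | C=C[C@@H]1C[C@H](C(=C)C)[C@@]1(C)CC[C@H](CC(=O)OC)C[C@H](C#C[Si](C(C)C)(C(C)C)C(C)C)CC=C(C)C | intermediate
22 | methyl (3S,5S)-3-{2-[(1S,2S,4R)-2-ethenyl-1-methyl-4-(prop-1-en-2-yl)cyclobutyl]ethyl}-5-ethynyl-8-methylnon-7-enoate | C=C[C@@H]1C[C@H](C(=C)C)[C@@]1(C)CC[C@H](CC(=O)OC)C[C@H](C#C)CC=C(C)C | intermediate
23 | methyl (3S,5S)-5-[(Z)-2-(9-borabicyclo[3.3.1]nonan-9-yl)-1-iodoethenyl]-3-{2-[(1S,2S,4R)-2-ethenyl-1-methyl-4-(prop-1-en-2-yl)cyclobutyl]ethyl}-8-methylnon-7-enoate | C=C[C@@H]1C[C@H](C(=C)C)[C@@]1(C)CC[C@H](CC(=O)OC)C[C@H](/C(I)=C/B2C3CCCC2CCC3)CC=C(C)C | intermediate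
24 | methyl (3S,5S)-3-{2-[(1S,2S,4R)-2-ethenyl-1-methyl-4-(prop-1-en-2-yl)cyclobutyl]ethyl}-5-(1-iodoethenyl)-8-methylnon-7-enoate | C=C[C@@H]1C[C@H](C(=C)C)[C@@]1(C)CC[C@H](CC(=O)OC)C[C@H](C(I)=C)CC=C(C)C | intermediate
25 | methyl (3S,5S)-3-{2-[(1S,2R,4R)-2-[2-(9-borabicyclo[3.3.1]nonan-9-yl)ethyl]-1-methyl-4-(prop-1-en-2-yl)cyclobutyl]ethyl}-5-(1-iodoethenyl)-8-methylnon-7-enoate | C1CCC2CCCC1B2CC[C@@H]3C[C@H](C(=C)C)[C@@]3(C)CC[C@H](CC(=O)OC)C[C@H](C(I)=C)CC=C(C)C | intermediate
26 | methyl 2-[(1S,4S,6S,10R,12R)-1-methyl-7-methylidene-6-(3-methylbut-2-en-1-yl)-12-(prop-1-en-2-yl)bicyclo[8.2.0]dodecan-4-yl]acetate | C=C1CC[C@@H]2C[C@H](C(=C)C)[C@@]2(C)CC[C@H](CC(=O)OC)C[C@H]1CC=C(C)C | intermediate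
27 | lithium 1-methoxy-2-[(1S,4S,6S,10R,12R)-1-methyl-7-methylidene-6-(3-methylbut-2-en-1-yl)-12-(prop-1-en-2-yl)bicyclo[8.2.0]dodecan-4-yl]ethen-1-olate | C=C1CC[C@@H]2C[C@H](C(=C)C)[C@@]2(C)CC[C@H](C=C(O[Li])OC)C[C@H]1CC=C(C)C | intermediate
28 | methyl 3-(dimethylamino)-2-[(1S,4S,6S,10R,12R)-1-methyl-7-methylidene-6-(3-methylbut-2-en-1-yl)-12-(prop-1-en-2-yl)bicyclo[8.2.0]dodecan-4-yl]propanoate (both C2 epimers) | C=C1CC[C@@H]2C[C@H](C(=C)C)[C@@]2(C)CC[C@H](C(CN(C)C)C(=O)OC)C[C@H]1CC=C(C)C | intermediate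
29 | 3-methoxy-N,N,N-trimethyl-2-[(1S,4S,6S,10R,12R)-1-methyl-7-methylidene-6-(3-methylbut-2-en-1-yl)-12-(prop-1-en-2-yl)bicyclo[8.2.0]dodecan-4-yl]-3-oxopropan-1-aminium iodide | C=C1CC[C@@H]2C[C@H](C(=C)C)[C@@]2(C)CC[C@H](C(C[N+](C)(C)C)C(=O)OC)C[C@H]1CC=C(C)C.[I-] | intermediate
30 | methyl 2-[(1S,4S,6R,10R,12R)-1-methyl-7-methylidene-6-(3-methylbut-2-en-1-yl)-12-(prop-1-en-2-yl)bicyclo[8.2.0]dodecan-4-yl]prop-2-enoate (CNP0314186.1) | C=C1CC[C@@H]2C[C@H](C(=C)C)[C@@]2(C)CC[C@H](C(=C)C(=O)OC)C[C@H]1CC=C(C)C | target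

Total step count: 17. Longest linear sequence: 12 steps (steps 1–7 and 13–17); steps 8–12 make the enoate fragment 19.

Steps most likely to fail

1. Step 16 (key step). What may go wrong: intermolecular coupling (oligomerisation), protodeboronation or β-hydride elimination of the alkylpalladium intermediate may outrun closure of the strained ten-membered ring. Fallback, setting out from 24 and coming back at 26: hydroboration–oxidation of the vinyl group (9-BBN; NaBO3) would give primary alcohol F1, and oxidation (TEMPO, PhI(OAc)2) would give aldehyde F2. An intramolecular Nozaki–Hiyama–Kishi reaction (CrCl2, NiCl2 cat., DMSO/THF, high dilution) would then close the same C7–C8 bond as allylic alcohol F3 (either C8 epimer serves). Methyl chloroformate/pyridine would give allylic carbonate F4, and formate hydrogenolysis (Pd(OAc)2, PBu3, HCO2NH4, THF), which delivers hydride to the more substituted allyl terminus, would remove the oxygen while keeping the alkene exocyclic, giving 26.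

2. Step 1. What may go wrong: poor facial selectivity in the conjugate addition of an alkenyl Grignard reagent to an α-substituted enone, or proton transfer and O-alkylation in place of C-alkylation of the magnesium enolate. Fallback, from 1 back to 3: the same addition–alkylation run with achiral CuBr·SMe2 would give racemic trans keto ester F5. Cleavage of the tert-butyl ester (TMSOTf, 2,6-lutidine; then H2O) would give racemic keto acid F6, to be resolved by crystallisation of its 1-phenylethylammonium salt F7 (using the amine antipode whose salt with the (1R,5R)-acid proves the less soluble). Acid work-up would free keto acid F8, and tert-butyl 2,2,2-trichloroacetimidate (BF3·OEt2 cat.) would re-esterify it to 3.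

3. Step 13. What may go wrong: slow or unselective addition of a hindered, functionalised Grignard reagent (competing 1,2-addition, mismatch of the ligand with the resident stereocentres). Fallback, from 18 and 12 back to 21: Horner–Wadsworth–Emmons reaction of 18 with diethyl {2-oxo-2-[(4R)-2-oxo-4-phenyl-1,3-oxazolidin-3-yl]ethyl}phosphonate (LiCl, iPr2NEt, MeCN) would give N-enoyl oxazolidinone F9. Grignard reagent 20 (from 12) with CuBr·SMe2 (1 equiv, THF/Me2S, −78 to −20 °C) should add to the magnesium-chelated s-cis enoyl imide on the face away from the phenyl group to give imide F10 with the 3S centre. MeOMgBr in MeOH would cleave the auxiliary and give 21.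

Further compounds
F1 | step 16 | methyl (3S,5S)-3-{2-[(1S,2S,4R)-2-(2-hydroxyethyl)-1-methyl-4-(prop-1-en-2-yl)cyclobutyl]ethyl}-5-(1-iodoethenyl)-8-methylnon-7-enoate | OCC[C@@H]1C[C@H](C(=C)C)[C@@]1(C)CC[C@H](CC(=O)OC)C[C@H](C(I)=C)CC=C(C)C
F2 | step 16 | methyl (3S,5S)-5-(1-iodoethenyl)-8-methyl-3-{2-[(1S,2S,4R)-1-methyl-2-(2-oxoethyl)-4-(prop-1-en-2-yl)cyclobutyl]ethyl}non-7-enoate | O=CC[C@@H]1C[C@H](C(=C)C)[C@@]1(C)CC[C@H](CC(=O)OC)C[C@H](C(I)=C)CC=C(C)C
F3 | step 16 | methyl 2-[(1S,4S,6S,10S,12R)-8-hydroxy-1-methyl-7-methylidene-6-(3-methylbut-2-en-1-yl)-12-(prop-1-en-2-yl)bicyclo[8.2.0]dodecan-4-yl]acetate (C8 epimers) | C=C1C(O)C[C@@H]2C[C@H](C(=C)C)[C@@]2(C)CC[C@H](CC(=O)OC)C[C@H]1CC=C(C)C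
F4 | step 16 | methyl 2-[(1S,4S,6S,10S,12R)-8-[(methoxycarbonyl)oxy]-1-methyl-7-methylidene-6-(3-methylbut-2-en-1-yl)-12-(prop-1-en-2-yl)bicyclo[8.2.0]dodecan-4-yl]acetate (C8 epimers) | C=C1C(OC(=O)OC)C[C@@H]2C[C@H](C(=C)C)[C@@]2(C)CC[C@H](CC(=O)OC)C[C@H]1CC=C(C)C
F5 | step 1 | racemic tert-butyl 2-[(1R*,5R*)-1-methyl-2-oxo-5-(prop-1-en-2-yl)cyclopentyl]acetate | O=C1CC[C@H](C(=C)C)[C@@]1(C)CC(=O)OC(C)(C)C.O=C1CC[C@@H](C(=C)C)[C@]1(C)CC(=O)OC(C)(C)C
F6 | step 1 | racemic 2-[(1R*,5R*)-1-methyl-2-oxo-5-(prop-1-en-2-yl)cyclopentyl]acetic acid | O=C1CC[C@H](C(=C)C)[C@@]1(C)CC(=O)O.O=C1CC[C@@H](C(=C)C)[C@]1(C)CC(=O)O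
F7 | step 1 | 1-phenylethan-1-aminium 2-[(1R,5R)-1-methyl-2-oxo-5-(prop-1-en-2-yl)cyclopentyl]acetate (one amine enantiomer, its configuration not encoded in the SMILES) | O=C1CC[C@H](C(=C)C)[C@@]1(C)CC(=O)[O-].CC([NH3+])c1ccccc1
F8 | step 1 | 2-[(1R,5R)-1-methyl-2-oxo-5-(prop-1-en-2-yl)cyclopentyl]acetic acid | O=C1CC[C@H](C(=C)C)[C@@]1(C)CC(=O)O
F9 | step 13 | (4R)-3-[(2E,5S)-8-methyl-5-{[tri(propan-2-yl)silyl]ethynyl}nona-2,7-dienoyl]-4-phenyl-1,3-oxazolidin-2-one | O=C1OC[C@@H](c2ccccc2)N1C(=O)/C=C/C[C@H](C#C[Si](C(C)C)(C(C)C)C(C)C)CC=C(C)C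
F10 | step 13 | (4R)-3-[(3S,5S)-3-{2-[(1S,2S,4R)-2-ethenyl-1-methyl-4-(prop-1-en-2-yl)cyclobutyl]ethyl}-8-methyl-5-{[tri(propan-2-yl)silyl]ethynyl}non-7-enoyl]-4-phenyl-1,3-oxazolidin-2-one | C=C[C@@H]1C[C@H](C(=C)C)[C@@]1(C)CC[C@H](CC(=O)N2[C@H](c3ccccc3)COC2=O)C[C@H](C#C[Si](C(C)C)(C(C)C)C(C)C)CC=C(C)C
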